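**Retrosynthetic overview**
- The (5S)-carbinol comes from the C5 ketone of a 2-alkyl-7,8-dihydro-4H-chromene-4,5(6H)-dione by asymmetric transfer hydrogenation; the stereocentre is set last.
- The pyran-4-one ring comes from acid cyclodehydration of a 2-(3-oxoacyl)cyclohexane-1,3-dione.
- Key C–C bond (pyranone C2–C3): crossed Claisen condensation of the acetyl-methyl dianion of 2-acetylcyclohexane-1,3-dione with the Weinreb amide of (13Z)-octadec-13-enoic acid.
- The Z-C18 acid comes from semihydrogenation of octadec-13-ynoic acid, itself from hex-1-yne and 12-bromododecanoic acid by acetylide alkylation.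
- Ring order: the carbocycle is bought ready-made in the triketone; the pyranone ring is closed second (step 5).

Assumption: hex-1-yne, 12-bromododecanoic acid and 2-acetylcyclohexane-1,3-dione are taken as catalogue chemicals; enolised polyketones are drawn as one tautomer.

**Step 1**
Reactants: 1 hex-1-yne; 2 12-bromododecanoic acid
Product: 4 octadec-13-ynoic acid, via hex-1-yn-1-yllithium 3 (not isolated)
Conditions: 1 (2.5 equiv), n-BuLi (2.4 equiv), THF, −78 to 0 °C; then 2, DMPU, 0 °C to rt, 16 h; aq. HCl
Reagents that add atoms: none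
Why: In this acetylide alkylation the first equivalent of lithium acetylide only converts the acid into its inert lithium carboxylate, and the second displaces the unhindered primary bromide by SN2 in the dipolar cosolvent, with no stereocentre formed.

**Step 2**
Reactants: 4 octadec-13-ynoic acid
Product: 5 (13Z)-octadec-13-enoic acid
Conditions: H2 (1 atm), 5% Pd/CaCO3 poisoned with Pb(OAc)2, quinoline, EtOAc, rt, stop after 1 equiv H2
Reagents that add atoms: none
Why: Lindlar semihydrogenation delivers both hydrogens syn on the poisoned palladium surface, giving the Z-alkene and stopping at the alkene stage, while the carboxylic acid is inert.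

**Step 3**
Reactants: 5 (13Z)-octadec-13-enoic acid
Product: 7 (13Z)-N-methoxy-N-methyloctadec-13-enamide, via 1-[(13Z)-octadec-13-enoyl]imidazole 6 (not isolated)
Conditions: CDI (1.2 equiv), CH2Cl2, rt, 1 h; then MeNH(OMe)·HCl (1.5 equiv), rt, 12 h
Reagents that add atoms: N,O-dimethylhydroxylamine hydrochloride, CNOC.Cl
Why: Weinreb amide formation through the acyl imidazolide is a mild, neutral acyl substitution that leaves the isolated Z-alkene untouched.

**Step 4**
Reactants: 7 (13Z)-N-methoxy-N-methyloctadec-13-enamide; 8 2-acetylcyclohexane-1,3-dione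
Product: 11 2-[(15Z)-3-oxoicos-15-enoyl]cyclohexane-1,3-dione, via dilithium acetyl-methyl dianion 9 (not isolated), via tetrahedral N-methoxy-N-methyl adduct 10 (not isolated)
Conditions: 8 (2.2 equiv), LiN(iPr)2 (4.5 equiv), THF, −78 to 0 °C, 1 h; then 7 (1.0 equiv), −78 to 0 °C, 3 h; cold 1 M HCl; crude product taken on
Reagents that add atoms: none
Why: In this crossed Claisen condensation of Hauser–Harris dianion type, the second deprotonation of the enolised triketone takes place at the acetyl methyl group and the dianion reacts at that terminal carbon with the Weinreb amide, whose chelated tetrahedral adduct blocks over-addition and releases the 1,3,5-tricarbonyl chain only on acidic quench.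

**Step 5**
Reactants: 11 2-[(15Z)-3-oxoicos-15-enoyl]cyclohexane-1,3-dione
Product: 12 2-[(12Z)-heptadec-12-en-1-yl]-7,8-dihydro-4H-chromene-4,5(6H)-dione
Conditions: TsOH·H2O (10 mol%), toluene, reflux, Dean–Stark, 2 h; aq. NaHCO3 wash (removes excess 8)
Reagents that add atoms: none
Why: Acid-catalysed cyclodehydration of a 1,3,5-tricarbonyl unit to a 4-pyranone closes the only possible six-membered oxygen ring (the two ring carbonyls are equivalent), and catalytic sulfonic acid is too mild to isomerise the isolated Z-alkene.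

**Step 6**
Reactants: 12 2-[(12Z)-heptadec-12-en-1-yl]-7,8-dihydro-4H-chromene-4,5(6H)-dione
Product: 13 (5S)-2-[(12Z)-heptadec-12-en-1-yl]-5-hydroxy-5,6,7,8-tetrahydro-4H-chromen-4-one
Conditions: RuCl[(S,S)-TsDPEN](p-cymene) (2 mol%), HCO2H/Et3N (5:2), EtOAc, 30 °C, 24 h
Reagents that add atoms: none
Why: In this Noyori asymmetric transfer hydrogenation the C5 ketone is the only reducible group (the pyranone carbonyl is a doubly vinylogous ester and the alkene is inert to the outer-sphere Ru–H/N–H transfer), and the (S,S)-ligand delivers hydride to the face that gives the (S)-carbinol, by analogy with 1-tetralone and chroman-4-one where the sp2 ring carbon takes the aryl role.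

**Compound list**
1 | hex-1-yne | CCCCC#C | starting material
2 | 12-bromododecanoic acid | OC(=O)CCCCCCCCCCCBr | starting material
3 | hex-1-yn-1-yllithium | [Li]C#CCCCC | intermediate (not isolated)
4 | octadec-13-ynoic acid | CCCCC#CCCCCCCCCCCCC(=O)O | intermediate
5 | (13Z)-octadec-13-enoic acid | CCCC/C=C\CCCCCCCCCCCC(=O)O | intermediate
6 | 1-[(13Z)-octadec-13-enoyl]-1H-imidazole | CCCC/C=C\CCCCCCCCCCCC(=O)n1ccnc1 | intermediate (not isolated)
7 | (13Z)-N-methoxy-N-methyloctadec-13-enamide | CCCC/C=C\CCCCCCCCCCCC(=O)N(C)OC | intermediate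
8 | 2-acetylcyclohexane-1,3-dione (enol form) | CC(=O)C1=C(O)CCCC1=O | starting material
9 | dilithium 2-(1-oxidoethenyl)-3-oxocyclohex-1-en-1-olate (acetyl-methyl dianion of 8) | [Li+].[Li+].C=C([O-])C1=C([O-])CCCC1=O | intermediate (not isolated)
10 | dilithium salt of the tetrahedral adduct 2-[(15Z)-3-hydroxy-3-[methoxy(methyl)amino]icos-15-enoyl]cyclohexane-1,3-dione (racemic at the aminal carbon) | [Li+].[Li+].CCCC/C=C\CCCCCCCCCCCC([O-])(N(C)OC)CC(=O)C1=C([O-])CCCC1=O | intermediate (not isolated)
11 | 2-[(15Z)-3-oxoicos-15-enoyl]cyclohexane-1,3-dione (enol form) | CCCC/C=C\CCCCCCCCCCCC(=O)CC(=O)C1=C(O)CCCC1=O | intermediate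
12 | 2-[(12Z)-heptadec-12-en-1-yl]-7,8-dihydro-4H-chromene-4,5(6H)-dione | CCCC/C=C\CCCCCCCCCCCc1cc(=O)c2c(o1)CCCC2=O | intermediate
13 | (5S)-2-[(12Z)-heptadec-12-en-1-yl]-5-hydroxy-5,6,7,8-tetrahydro-4H-chromen-4-one | CCCC/C=C\CCCCCCCCCCCc1cc(=O)c2c(o1)CCC[C@@H]2O | target

**Totals**
Total step count: 6. Longest linear sequence: 6 steps (1/2 → 4 → 5 → 7 → 11 → 12 → 13); 8 enters at step 4.

**Steps most likely to fail, with fallbacks**

Step 4 (dianion Claisen). The risks are a wrong site of second deprotonation or a sluggish acylation. The fallback sets out from acid 5 and comes back at 12, using the unambiguous C2 nucleophile of cyclohexane-1,3-dione instead of a carbanion. Acid 5 is condensed with Meldrum's acid (DCC, DMAP, CH2Cl2, 0 °C to rt) to give 5-[(13Z)-1-hydroxyoctadec-13-en-1-ylidene]-2,2-dimethyl-1,3-dioxane-4,6-dione F1. Heating F1 with cyclohexane-1,3-dione (1.5 equiv, toluene, 100 °C) expels acetone and CO2 and releases the acylketene (15Z)-icosa-1,15-diene-1,3-dione F2. F2 is captured at C2 of the dione enol in a formal [4+2] C-acylation/O-cyclisation, and a final TsOH·H2O-promoted dehydration gives 12.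

Step 5 (cyclodehydration). The risks are incomplete closure, retro-Claisen cleavage or acid damage to the alkene. The fallback sets out from 11 and comes back at 12, replacing protic dehydration by activation and base-mediated ring closure. Oxalyl chloride (1.1 equiv, cat. DMF, CH2Cl2, 0 °C) converts the ring enol into the vinylogous acid chloride 3-chloro-2-[(15Z)-3-oxoicos-15-enoyl]cyclohex-2-en-1-one F3. Et3N (2.5 equiv, CH2Cl2, 0 °C to rt) then lets the side-chain enolate oxygen displace chloride by intramolecular addition–elimination, giving 12 without heat or strong acid.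

Step 6 (asymmetric transfer hydrogenation). The risks are low rate or insufficient ee on this peri-carbonyl ketone. The fallback sets out from 12 and comes back at 13, replacing catalyst control by resolution. Luche reduction (NaBH4, CeCl3·7H2O, MeOH, −40 °C) gives racemic 2-[(12Z)-heptadec-12-en-1-yl]-5-hydroxy-5,6,7,8-tetrahydro-4H-chromen-4-one F4. Kinetic resolution with Candida antarctica lipase B and vinyl acetate (MTBE, 30 °C) acylates the (R)-enantiomer, as for 1-tetralol, to (5R)-2-[(12Z)-heptadec-12-en-1-yl]-4-oxo-5,6,7,8-tetrahydro-4H-chromen-5-yl acetate F5. The unreacted (S)-alcohol, separated by chromatography, is 13 (at most 50%).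

**Further compounds**
F1 | step 4 | 5-[(13Z)-1-hydroxyoctadec-13-en-1-ylidene]-2,2-dimethyl-1,3-dioxane-4,6-dione | CCCC/C=C\CCCCCCCCCCCC(O)=C1C(=O)OC(C)(C)OC1=O
F2 | step 4 | (15Z)-icosa-1,15-diene-1,3-dione (acylketene) | CCCC/C=C\CCCCCCCCCCCC(=O)C=C=O
F3 | step 5 | 3-chloro-2-[(15Z)-3-oxoicos-15-enoyl]cyclohex-2-en-1-one | CCCC/C=C\CCCCCCCCCCCC(=O)CC(=O)C1=C(Cl)CCCC1=O
F4 | step 6 | racemic 2-[(12Z)-heptadec-12-en-1-yl]-5-hydroxy-5,6,7,8-tetrahydro-4H-chromen-4-one | CCCC/C=C\CCCCCCCCCCCc1cc(=O)c2c(o1)CCCC2O
F5 | step 6 | (5R)-2-[(12Z)-heptadec-12-en-1-yl]-4-oxo-5,6,7,8-tetrahydro-4H-chromen-5-yl acetate | CCCC/C=C\CCCCCCCCCCCc1cc(=O)c2c(o1)CCC[C@H]2OC(C)=O
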